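**Retrosynthetic overview**
- Last: peracid epoxidation of C4=C5. Before that: acetylation of O9, methacryloylation of O8 and unmasking of the α-methylene lactone.
- Ten-membered ring: closed at C9–C10 by a new intramolecular nickel/photoredox decarboxylative vinylation of a dioxolane acid onto a (Z)-2-bromo enoate (sets C9, keeps the C1=C10 geometry).
- Seco chain: C1=C10 with C14 by a bromo-Wittig reaction; C2–C3 and the 4E alkene by a Claisen rearrangement; C3/C4/C15 by isopropenyl addition to the C5 aldehyde.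
- C7–C8: decarboxylative Giese addition of an L-threitol-derived dioxolanyl radical to an (S)-butenolide (sets C7 and C8); both threitol CH2OH carbons finally leave as CO2.
- Ring order: butenolide and dioxolane (bought) → saturated γ-lactone → ten-membered carbocycle → acetonide off → epoxide.

Assumption and conventions: the SMILES is taken as the (4R,5R,6S,7R,8S,9S) melampolide with C2 and C9 cis on C1=C10 (1(10)E by CIP); positions follow germacranolide numbering (ring C1–C10, lactone C11–C13 with carbonyl C12, ester carbon C14, methyl C15); TBS = tert-butyldimethylsilyl, TBDPS = tert-butyldiphenylsilyl, PMB = 4-methoxybenzyl, "X-oxymethyl" = CH2O–X; 1, 3 and all simple reagents (including 4-methoxybenzyl chloromethyl ether) are bought.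

**Route**

Step 1
Reactants: 1 (5S)-5-(hydroxymethyl)furan-2(5H)-one
Product: 2 (5S)-5-(TBS-oxymethyl)furan-2(5H)-one
Conditions: TBSCl, imidazole, CH2Cl2, 0 °C to rt
Reagents that add atoms: tert-butyldimethylsilyl chloride, CC(C)(C)[Si](C)(C)Cl
Why: Silyl ether formation on the primary alcohol; the (S) center (future C6) is not touched.

Step 2
Reactants: 3 (4S,5S)-2,2-dimethyl-1,3-dioxolane-4,5-dimethanol
Product: 4 [(4S,5S)-5-(TBDPS-oxymethyl)-2,2-dimethyl-1,3-dioxolan-4-yl]methanol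
Conditions: 3 (3 equiv), TBDPSCl (1 equiv), imidazole, THF, 0 °C
Reagents that add atoms: tert-butyldiphenylsilyl chloride, CC(C)(C)[Si](Cl)(c1ccccc1)c1ccccc1
Why: Monosilylation (silyl ether formation) of a C2-symmetric diol used in excess, so only one of the two equivalent hydroxyls reacts and no stereocenter is touched.

Step 3
Reactants: 4 [(4S,5S)-5-(TBDPS-oxymethyl)-2,2-dimethyl-1,3-dioxolan-4-yl]methanol
Product: 6 (4R,5S)-5-(TBDPS-oxymethyl)-2,2-dimethyl-1,3-dioxolane-4-carboxylic acid, via dioxolane aldehyde 5 (not isolated)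
Conditions: TEMPO (10 mol%), PhI(OAc)2 (2.2 equiv), MeCN/H2O 1:1, rt
Reagents that add atoms: water, O
Why: Oxoammonium (TEMPO) oxidation takes the primary alcohol through the aldehyde hydrate to the acid under near-neutral conditions that do not epimerise the α-center.

Step 4
Reactants: 6 (4R,5S)-5-(TBDPS-oxymethyl)-2,2-dimethyl-1,3-dioxolane-4-carboxylic acid; 2 (5S)-5-(TBS-oxymethyl)furan-2(5H)-one
Product: 7 (4S,5S)-4-[(4S,5S)-5-(TBDPS-oxymethyl)-2,2-dimethyl-1,3-dioxolan-4-yl]-5-(TBS-oxymethyl)oxolan-2-one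
Conditions: [Ir{dF(CF3)ppy}2(dtbbpy)]PF6 (1 mol%), K2HPO4, 2 (1.5 equiv), DMF, 450 nm LEDs, rt
Reagents that add atoms: none
Why: Photoredox decarboxylative Giese addition forms C7–C8: the dioxolanyl radical adds to the butenolide β-carbon anti to the silyloxymethyl group (sets C7), and the radical carbon is attacked anti to its own ring neighbour (sets C8, trans-dioxolane).

Step 5
Reactants: 7 (4S,5S)-4-[(4S,5S)-5-(TBDPS-oxymethyl)-2,2-dimethyl-1,3-dioxolan-4-yl]-5-(TBS-oxymethyl)oxolan-2-one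
Product: 9 (3R,4S,5S)-4-[(4S,5S)-5-(TBDPS-oxymethyl)-2,2-dimethyl-1,3-dioxolan-4-yl]-3-(PMB-oxymethyl)-5-(TBS-oxymethyl)oxolan-2-one, via lithium enolate 8 (not isolated)
Conditions: LiN(i-Pr)2, THF, −78 °C; then 4-methoxybenzyl chloromethyl ether, −78 to −20 °C
Reagents that add atoms: 4-methoxybenzyl chloromethyl ether, COc1ccc(COCCl)cc1
Why: Lactone enolate alkylation installs C13 as a protected hydroxymethyl group anti to the C7 substituent; this masks the α-methylene lactone (no Michael acceptor until step 16), and the C11 center is removed later.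

Step 6
Reactants: 9 (3R,4S,5S)-4-[(4S,5S)-5-(TBDPS-oxymethyl)-2,2-dimethyl-1,3-dioxolan-4-yl]-3-(PMB-oxymethyl)-5-(TBS-oxymethyl)oxolan-2-one
Product: 10 (3R,4S,5S)-4-[(4S,5S)-5-(TBDPS-oxymethyl)-2,2-dimethyl-1,3-dioxolan-4-yl]-5-(hydroxymethyl)-3-(PMB-oxymethyl)oxolan-2-one
Conditions: HF·pyridine, pyridine, THF, 0 °C
Reagents that add atoms: none
Why: Chemoselective desilylation, since the primary TBS ether is cleaved much faster than the TBDPS ether and the buffered medium spares the acetonide.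

Step 7
Reactants: 10 (3R,4S,5S)-4-[(4S,5S)-5-(TBDPS-oxymethyl)-2,2-dimethyl-1,3-dioxolan-4-yl]-5-(hydroxymethyl)-3-(PMB-oxymethyl)oxolan-2-one
Product: 11 (2S,3R,4R)-3-[(4S,5S)-5-(TBDPS-oxymethyl)-2,2-dimethyl-1,3-dioxolan-4-yl]-4-(PMB-oxymethyl)-5-oxooxolane-2-carbaldehyde
Conditions: Dess–Martin periodinane, CH2Cl2, 0 °C to rt; used crude
Reagents that add atoms: none
Why: Dess–Martin oxidation gives the C5 aldehyde without base, so the α-acyloxy center C6 is not epimerised.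

Step 8
Reactants: 11 (2S,3R,4R)-3-[(4S,5S)-5-(TBDPS-oxymethyl)-2,2-dimethyl-1,3-dioxolan-4-yl]-4-(PMB-oxymethyl)-5-oxooxolane-2-carbaldehyde
Product: 12 (3R,4R,5S)-4-[(4S,5S)-5-(TBDPS-oxymethyl)-2,2-dimethyl-1,3-dioxolan-4-yl]-5-[(1RS)-1-hydroxy-2-methylprop-2-enyl]-3-(PMB-oxymethyl)oxolan-2-one
Conditions: 2-bromopropene, CrCl2, NiCl2 (2 mol%), DMF, rt
Reagents that add atoms: 2-bromopropene, CC(Br)=C
Why: Nozaki–Hiyama–Kishi addition of the isopropenyl organochromium reagent to the aldehyde only (lactone untouched) brings in C4, C3 and C15; the C5 carbinol forms as an epimer mixture, which does not matter because this center becomes sp2 in step 10.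

Step 9
Reactants: 12 (3R,4R,5S)-4-[(4S,5S)-5-(TBDPS-oxymethyl)-2,2-dimethyl-1,3-dioxolan-4-yl]-5-[(1RS)-1-hydroxy-2-methylprop-2-enyl]-3-(PMB-oxymethyl)oxolan-2-one
Product: 13 (3R,4R,5S)-4-[(4S,5S)-5-(TBDPS-oxymethyl)-2,2-dimethyl-1,3-dioxolan-4-yl]-5-[(1RS)-1-(ethenyloxy)-2-methylprop-2-enyl]-3-(PMB-oxymethyl)oxolan-2-one
Conditions: Pd(OCOCF3)2 (5 mol%), 4,7-diphenyl-1,10-phenanthroline (5 mol%), Et3N (10 mol%), butyl vinyl ether, 75 °C
Reagents that add atoms: butyl vinyl ether, C=COCCCC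
Why: Palladium-catalysed transfer vinylation (transetherification) turns the secondary allylic alcohol into the allyl vinyl ether needed for the Claisen step.

Step 10
Reactants: 13 (3R,4R,5S)-4-[(4S,5S)-5-(TBDPS-oxymethyl)-2,2-dimethyl-1,3-dioxolan-4-yl]-5-[(1RS)-1-(ethenyloxy)-2-methylprop-2-enyl]-3-(PMB-oxymethyl)oxolan-2-one
Product: 14 (4E)-5-[(2R,3S,4R)-3-[(4S,5S)-5-(TBDPS-oxymethyl)-2,2-dimethyl-1,3-dioxolan-4-yl]-4-(PMB-oxymethyl)-5-oxooxolan-2-yl]-4-methylpent-4-enal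
Conditions: toluene, BHT (cat.), 130 °C, sealed tube
Reagents that add atoms: none
Why: Claisen rearrangement through a chair transition state with the lactone substituent equatorial (the 2-methyl group penalises the axial alternative) forms C2–C3 and the 4E trisubstituted alkene from either C5 epimer and delivers C1 as an aldehyde.

Step 11
Reactants: 14 (4E)-5-[(2R,3S,4R)-3-[(4S,5S)-5-(TBDPS-oxymethyl)-2,2-dimethyl-1,3-dioxolan-4-yl]-4-(PMB-oxymethyl)-5-oxooxolan-2-yl]-4-methylpent-4-enal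
Product: 15 methyl (2Z,6E)-2-bromo-7-[(2R,3S,4R)-3-[(4S,5S)-5-(TBDPS-oxymethyl)-2,2-dimethyl-1,3-dioxolan-4-yl]-4-(PMB-oxymethyl)-5-oxooxolan-2-yl]-6-methylhepta-2,6-dienoate
Conditions: Ph3P=CHCO2Me, N-bromosuccinimide, CH2Cl2, −20 °C; then 14, −20 °C to rt
Reagents that add atoms: methyl (triphenylphosphoranylidene)acetate, COC(=O)C=P(c1ccccc1)(c1ccccc1)c1ccccc1; N-bromosuccinimide, O=C1CCC(=O)N1Br
Why: Wittig reaction with the stabilised bromo ylide made in the flask puts the ester trans to the chain (Z bromo enoate), adds C10 and C14 and fixes the later C1=C10 geometry.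

Step 12
Reactants: 15 methyl (2Z,6E)-2-bromo-7-[(2R,3S,4R)-3-[(4S,5S)-5-(TBDPS-oxymethyl)-2,2-dimethyl-1,3-dioxolan-4-yl]-4-(PMB-oxymethyl)-5-oxooxolan-2-yl]-6-methylhepta-2,6-dienoate
Product: 16 methyl (2Z,6E)-2-bromo-7-[(2R,3S,4R)-3-[(4S,5S)-5-(hydroxymethyl)-2,2-dimethyl-1,3-dioxolan-4-yl]-4-(PMB-oxymethyl)-5-oxooxolan-2-yl]-6-methylhepta-2,6-dienoate
Conditions: Bu4NF, AcOH, THF, 0 °C to rt
Reagents that add atoms: none
Why: Fluoride desilylation buffered with AcOH frees the primary alcohol without harming the lactone or the bromo enoate.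

Step 13
Reactants: 16 methyl (2Z,6E)-2-bromo-7-[(2R,3S,4R)-3-[(4S,5S)-5-(hydroxymethyl)-2,2-dimethyl-1,3-dioxolan-4-yl]-4-(PMB-oxymethyl)-5-oxooxolan-2-yl]-6-methylhepta-2,6-dienoate
Product: 18 (4R,5S)-5-[(2R,3S,4R)-2-[(1E,5Z)-6-bromo-7-methoxy-2-methyl-7-oxohepta-1,5-dienyl]-4-(PMB-oxymethyl)-5-oxooxolan-3-yl]-2,2-dimethyl-1,3-dioxolane-4-carboxylic acid, via aldehyde 17 (not isolated)
Conditions: TEMPO (20 mol%), PhI(OAc)2 (2.5 equiv), MeCN/pH 7 buffer, rt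
Reagents that add atoms: water, O
Why: Oxoammonium (TEMPO) oxidation of the primary alcohol via the aldehyde hydrate gives the α-alkoxy acid that serves as radical precursor; alkenes and the PMB ether are tolerated.

Step 14
Reactants: 18 (4R,5S)-5-[(2R,3S,4R)-2-[(1E,5Z)-6-bromo-7-methoxy-2-methyl-7-oxohepta-1,5-dienyl]-4-(PMB-oxymethyl)-5-oxooxolan-3-yl]-2,2-dimethyl-1,3-dioxolane-4-carboxylic acid
Product: 19 methyl (1(10)E,4E,6R,7S,8S,9S,11R)-8,9-(isopropylidenedioxy)-13-(PMB-oxy)germacra-1(10),4-dien-12,6-olid-14-oate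
Conditions: [Ir{dF(CF3)ppy}2(dtbbpy)]PF6 (2 mol%), NiCl2·dme (20 mol%), 4,4′-di-tert-butyl-2,2′-bipyridine (25 mol%), K2HPO4 (2 equiv), degassed DMF (1 mM), 450 nm LEDs, rt
Reagents that add atoms: none
Why: Proposed new method: an intramolecular nickel/photoredox decarboxylative C(sp3)–C(sp2) cross-coupling used to close a carbocycle, in which the excited iridium photocatalyst oxidises the carboxylate of 18, loss of CO2 gives the nucleophilic dioxolanyl radical at C9, the nickel centre that has inserted (as zerovalent nickel) into the C10–Br bond of the same molecule captures it, and reductive elimination from trivalent nickel forms C9–C10 and the ten-membered ring; C9 is set trans to the C8 substituent on the dioxolane (the radical is trapped on the face away from its ring neighbour, as in step 4), the Z bromo enoate couples with retention so that C2 and C9 end up cis, and the masked C11 plus 1 mM dilution suppress radical conjugate addition and oligomerisation; the closest known reaction is the intermolecular decarboxylative vinylation of α-oxy acids with vinyl halides under the same dual catalysis, which has not been shown as a ring closure of a carbocycle or with a tethered 2-bromo enoate.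

Step 15
Reactants: 19 methyl (1(10)E,4E,6R,7S,8S,9S,11R)-8,9-(isopropylidenedioxy)-13-(PMB-oxy)germacra-1(10),4-dien-12,6-olid-14-oate
Product: 20 methyl (1(10)E,4E,6R,7S,8S,9S,11R)-13-hydroxy-8,9-(isopropylidenedioxy)germacra-1(10),4-dien-12,6-olid-14-oate
Conditions: DDQ, CH2Cl2/pH 7 buffer 10:1, 0 °C
Reagents that add atoms: none
Why: Oxidative PMB ether cleavage through the benzylic oxocarbenium ion frees the C13 alcohol; nothing else in 19 is electron-rich enough to be oxidised.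

Step 16
Reactants: 20 methyl (1(10)E,4E,6R,7S,8S,9S,11R)-13-hydroxy-8,9-(isopropylidenedioxy)germacra-1(10),4-dien-12,6-olid-14-oate
Product: 22 methyl (1(10)E,4E,6R,7S,8S,9S)-8,9-(isopropylidenedioxy)germacra-1(10),4,11(13)-trien-12,6-olid-14-oate, via mesylate 21 (not isolated)
Conditions: MsCl, Et3N, CH2Cl2, 0 °C; then DBU, rt
Reagents that add atoms: none
Why: Mesylation followed by E1cB elimination of the β-mesyloxy lactone gives the α-methylene lactone and removes the C11 stereocenter.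

Step 17
Reactants: 22 methyl (1(10)E,4E,6R,7S,8S,9S)-8,9-(isopropylidenedioxy)germacra-1(10),4,11(13)-trien-12,6-olid-14-oate
Product: 23 methyl (1(10)E,4E,6R,7R,8S,9S)-8,9-dihydroxygermacra-1(10),4,11(13)-trien-12,6-olid-14-oate
Conditions: AcOH/H2O 4:1, 45 °C
Reagents that add atoms: none
Why: Mild acid-catalysed acetal hydrolysis frees the 8,9-diol; the ester-deactivated C1=C10 alkene disfavours transannular cyclisation.

Step 18
Reactants: 23 methyl (1(10)E,4E,6R,7R,8S,9S)-8,9-dihydroxygermacra-1(10),4,11(13)-trien-12,6-olid-14-oate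
Product: 24 methyl (1(10)E,4E,6R,7R,8S,9S)-9-acetoxy-8-hydroxygermacra-1(10),4,11(13)-trien-12,6-olid-14-oate
Conditions: Ac2O (1.1 equiv), pyridine, CH2Cl2, −20 °C
Reagents that add atoms: acetic anhydride, CC(=O)OC(C)=O
Why: Regioselective acylation (esterification): the allylic 9-hydroxyl, next to the trigonal C10 and hydrogen-bonded to the C14 ester carbonyl, is expected to react before the 8-hydroxyl wedged between C7 and C9.

Step 19
Reactants: 24 methyl (1(10)E,4E,6R,7R,8S,9S)-9-acetoxy-8-hydroxygermacra-1(10),4,11(13)-trien-12,6-olid-14-oate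
Product: 25 methyl (1(10)E,4E,6R,7S,8S,9S)-9-acetoxy-8-(methacryloyloxy)germacra-1(10),4,11(13)-trien-12,6-olid-14-oate
Conditions: methacrylic anhydride, Et3N, DMAP (cat.), CH2Cl2, rt
Reagents that add atoms: methacrylic anhydride, CC(=C)C(=O)OC(=O)C(C)=C
Why: DMAP-catalysed acyl transfer (esterification) onto the remaining hindered 8-hydroxyl.

Step 20
Reactants: 25 methyl (1(10)E,4E,6R,7S,8S,9S)-9-acetoxy-8-(methacryloyloxy)germacra-1(10),4,11(13)-trien-12,6-olid-14-oate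
Product: 26 methyl (1(10)E,4R,5R,6S,7R,8S,9S)-9-acetoxy-4,5-epoxy-8-(methacryloyloxy)germacra-1(10),11(13)-dien-12,6-olid-14-oate (CNP0153978.3)
Conditions: mCPBA (1.2 equiv), CH2Cl2, 0 °C
Reagents that add atoms: 3-chloroperoxybenzoic acid (mCPBA), OOC(=O)c1cccc(Cl)c1
Why: Prilezhaev epoxidation of the only electron-rich alkene; with C6–H eclipsing the C4 methyl group (A1,3 strain) the ring chain through C7 covers one face of the E alkene, so the peracid adds from the open face syn to the C6–O bond and gives the 4R,5R trans-epoxide.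

**Compound list**
1 | (5S)-5-(hydroxymethyl)furan-2(5H)-one | OC[C@H]1OC(=O)C=C1 | starting material
2 | (5S)-5-(TBS-oxymethyl)furan-2(5H)-one | CC(C)(C)[Si](C)(C)OC[C@H]1OC(=O)C=C1 | intermediate
3 | (4S,5S)-2,2-dimethyl-1,3-dioxolane-4,5-dimethanol | OC[C@@H]1OC(C)(C)O[C@H]1CO | starting material
4 | [(4S,5S)-5-(TBDPS-oxymethyl)-2,2-dimethyl-1,3-dioxolan-4-yl]methanol | OC[C@@H]1OC(C)(C)O[C@H]1CO[Si](c1ccccc1)(c1ccccc1)C(C)(C)C | intermediate
5 | dioxolane aldehyde: (4R,5S)-5-(TBDPS-oxymethyl)-2,2-dimethyl-1,3-dioxolane-4-carbaldehyde | O=C[C@@H]1OC(C)(C)O[C@H]1CO[Si](c1ccccc1)(c1ccccc1)C(C)(C)C | intermediate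
6 | (4R,5S)-5-(TBDPS-oxymethyl)-2,2-dimethyl-1,3-dioxolane-4-carboxylic acid | OC(=O)[C@@H]1OC(C)(C)O[C@H]1CO[Si](c1ccccc1)(c1ccccc1)C(C)(C)C | intermediate
7 | (4S,5S)-4-[(4S,5S)-5-(TBDPS-oxymethyl)-2,2-dimethyl-1,3-dioxolan-4-yl]-5-(TBS-oxymethyl)oxolan-2-one | O=C1C[C@H]([C@@H]2OC(C)(C)O[C@H]2CO[Si](c2ccccc2)(c2ccccc2)C(C)(C)C)[C@@H](CO[Si](C)(C)C(C)(C)C)O1 | intermediate
8 | lithium enolate of 7 (C11=C12 enolate) | [Li+].[O-]C1=C[C@H]([C@@H]2OC(C)(C)O[C@H]2CO[Si](c2ccccc2)(c2ccccc2)C(C)(C)C)[C@@H](CO[Si](C)(C)C(C)(C)C)O1 | intermediate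
9 | (3R,4S,5S)-4-[(4S,5S)-5-(TBDPS-oxymethyl)-2,2-dimethyl-1,3-dioxolan-4-yl]-3-(PMB-oxymethyl)-5-(TBS-oxymethyl)oxolan-2-one | O=C1[C@@H](COCc2ccc(OC)cc2)[C@H]([C@@H]2OC(C)(C)O[C@H]2CO[Si](c2ccccc2)(c2ccccc2)C(C)(C)C)[C@@H](CO[Si](C)(C)C(C)(C)C)O1 | intermediate
10 | (3R,4S,5S)-4-[(4S,5S)-5-(TBDPS-oxymethyl)-2,2-dimethyl-1,3-dioxolan-4-yl]-5-(hydroxymethyl)-3-(PMB-oxymethyl)oxolan-2-one | O=C1[C@@H](COCc2ccc(OC)cc2)[C@H]([C@@H]2OC(C)(C)O[C@H]2CO[Si](c2ccccc2)(c2ccccc2)C(C)(C)C)[C@@H](CO)O1 | intermediate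
11 | (2S,3R,4R)-3-[(4S,5S)-5-(TBDPS-oxymethyl)-2,2-dimethyl-1,3-dioxolan-4-yl]-4-(PMB-oxymethyl)-5-oxooxolane-2-carbaldehyde | O=C1[C@@H](COCc2ccc(OC)cc2)[C@H]([C@@H]2OC(C)(C)O[C@H]2CO[Si](c2ccccc2)(c2ccccc2)C(C)(C)C)[C@@H](C=O)O1 | intermediate
12 | (3R,4R,5S)-4-[(4S,5S)-5-(TBDPS-oxymethyl)-2,2-dimethyl-1,3-dioxolan-4-yl]-5-[(1RS)-1-hydroxy-2-methylprop-2-enyl]-3-(PMB-oxymethyl)oxolan-2-one (C5 epimer mixture) | O=C1[C@@H](COCc2ccc(OC)cc2)[C@H]([C@@H]2OC(C)(C)O[C@H]2CO[Si](c2ccccc2)(c2ccccc2)C(C)(C)C)[C@@H](C(O)C(C)=C)O1 | intermediate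
13 | (3R,4R,5S)-4-[(4S,5S)-5-(TBDPS-oxymethyl)-2,2-dimethyl-1,3-dioxolan-4-yl]-5-[(1RS)-1-(ethenyloxy)-2-methylprop-2-enyl]-3-(PMB-oxymethyl)oxolan-2-one (C5 epimer mixture) | O=C1[C@@H](COCc2ccc(OC)cc2)[C@H]([C@@H]2OC(C)(C)O[C@H]2CO[Si](c2ccccc2)(c2ccccc2)C(C)(C)C)[C@@H](C(OC=C)C(C)=C)O1 | intermediate
14 | (4E)-5-[(2R,3S,4R)-3-[(4S,5S)-5-(TBDPS-oxymethyl)-2,2-dimethyl-1,3-dioxolan-4-yl]-4-(PMB-oxymethyl)-5-oxooxolan-2-yl]-4-methylpent-4-enal | O=C1[C@@H](COCc2ccc(OC)cc2)[C@H]([C@@H]2OC(C)(C)O[C@H]2CO[Si](c2ccccc2)(c2ccccc2)C(C)(C)C)[C@@H](/C=C(\C)CCC=O)O1 | intermediate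
15 | methyl (2Z,6E)-2-bromo-7-[(2R,3S,4R)-3-[(4S,5S)-5-(TBDPS-oxymethyl)-2,2-dimethyl-1,3-dioxolan-4-yl]-4-(PMB-oxymethyl)-5-oxooxolan-2-yl]-6-methylhepta-2,6-dienoate | O=C1[C@@H](COCc2ccc(OC)cc2)[C@H]([C@@H]2OC(C)(C)O[C@H]2CO[Si](c2ccccc2)(c2ccccc2)C(C)(C)C)[C@@H](/C=C(\C)CC/C=C(\Br)C(=O)OC)O1 | intermediate
16 | methyl (2Z,6E)-2-bromo-7-[(2R,3S,4R)-3-[(4S,5S)-5-(hydroxymethyl)-2,2-dimethyl-1,3-dioxolan-4-yl]-4-(PMB-oxymethyl)-5-oxooxolan-2-yl]-6-methylhepta-2,6-dienoate | O=C1[C@@H](COCc2ccc(OC)cc2)[C@H]([C@@H]2OC(C)(C)O[C@H]2CO)[C@@H](/C=C(\C)CC/C=C(\Br)C(=O)OC)O1 | intermediate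
17 | aldehyde: methyl (2Z,6E)-2-bromo-7-[(2R,3S,4R)-3-[(4S,5R)-5-formyl-2,2-dimethyl-1,3-dioxolan-4-yl]-4-(PMB-oxymethyl)-5-oxooxolan-2-yl]-6-methylhepta-2,6-dienoate | O=C1[C@@H](COCc2ccc(OC)cc2)[C@H]([C@@H]2OC(C)(C)O[C@H]2C=O)[C@@H](/C=C(\C)CC/C=C(\Br)C(=O)OC)O1 | intermediate
18 | (4R,5S)-5-[(2R,3S,4R)-2-[(1E,5Z)-6-bromo-7-methoxy-2-methyl-7-oxohepta-1,5-dienyl]-4-(PMB-oxymethyl)-5-oxooxolan-3-yl]-2,2-dimethyl-1,3-dioxolane-4-carboxylic acid | O=C1[C@@H](COCc2ccc(OC)cc2)[C@H]([C@@H]2OC(C)(C)O[C@H]2C(O)=O)[C@@H](/C=C(\C)CC/C=C(\Br)C(=O)OC)O1 | intermediate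
19 | methyl (1(10)E,4E,6R,7S,8S,9S,11R)-8,9-(isopropylidenedioxy)-13-(PMB-oxy)germacra-1(10),4-dien-12,6-olid-14-oate | CC1(C)O[C@H]2[C@H]3[C@H](COCc4ccc(OC)cc4)C(=O)O[C@@H]3/C=C(\C)CC/C=C(/C(=O)OC)[C@@H]2O1 | intermediate
20 | methyl (1(10)E,4E,6R,7S,8S,9S,11R)-13-hydroxy-8,9-(isopropylidenedioxy)germacra-1(10),4-dien-12,6-olid-14-oate | CC1(C)O[C@H]2[C@H]3[C@H](CO)C(=O)O[C@@H]3/C=C(\C)CC/C=C(/C(=O)OC)[C@@H]2O1 | intermediate
21 | mesylate: 13-O-methanesulfonyl derivative of 20 | CC1(C)O[C@H]2[C@H]3[C@H](COS(C)(=O)=O)C(=O)O[C@@H]3/C=C(\C)CC/C=C(/C(=O)OC)[C@@H]2O1 | intermediate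
22 | methyl (1(10)E,4E,6R,7S,8S,9S)-8,9-(isopropylidenedioxy)germacra-1(10),4,11(13)-trien-12,6-olid-14-oate | CC1(C)O[C@H]2[C@H]3C(=C)C(=O)O[C@@H]3/C=C(\C)CC/C=C(/C(=O)OC)[C@@H]2O1 | intermediate
23 | methyl (1(10)E,4E,6R,7R,8S,9S)-8,9-dihydroxygermacra-1(10),4,11(13)-trien-12,6-olid-14-oate | O[C@H]1[C@H]2C(=C)C(=O)O[C@@H]2/C=C(\C)CC/C=C(/C(=O)OC)[C@@H]1O | intermediate
24 | methyl (1(10)E,4E,6R,7R,8S,9S)-9-acetoxy-8-hydroxygermacra-1(10),4,11(13)-trien-12,6-olid-14-oate | O[C@H]1[C@H]2C(=C)C(=O)O[C@@H]2/C=C(\C)CC/C=C(/C(=O)OC)[C@@H]1OC(C)=O | intermediate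
25 | methyl (1(10)E,4E,6R,7S,8S,9S)-9-acetoxy-8-(methacryloyloxy)germacra-1(10),4,11(13)-trien-12,6-olid-14-oate | C=C(C)C(=O)O[C@H]1[C@H]2C(=C)C(=O)O[C@@H]2/C=C(\C)CC/C=C(/C(=O)OC)[C@@H]1OC(C)=O | intermediate
26 | methyl (1(10)E,4R,5R,6S,7R,8S,9S)-9-acetoxy-4,5-epoxy-8-(methacryloyloxy)germacra-1(10),11(13)-dien-12,6-olid-14-oate (CNP0153978.3) | C=C(C)C(=O)O[C@H]1[C@H]2C(=C)C(=O)O[C@@H]2[C@H]2O[C@]2(C)CC/C=C(/C(=O)OC)[C@@H]1OC(C)=O | target

**Count and risks**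

Total: 20 steps. Longest linear sequence: 19 steps (3 → 26 through steps 2 to 20); step 1 is the only side branch.

Most likely to fail, first: step 14, the proposed new macrocyclisation. The ring strain of the ten-membered ring, protodecarboxylation at C9 and light-induced Z/E drift of the bromo enoate can all cut it down. The fallback uses known chemistry only, sets out from aldehyde 14 and comes back to the route at 19. Wittig methylenation of 14 (Ph3P=CH2, THF, −78 °C) gives the C1 vinyl lactone F1. Bu4NF/AcOH removes the silyl group to give the primary alcohol F2, and Dess–Martin oxidation gives the dioxolane aldehyde F3. The Ohira–Bestmann reagent (dimethyl (1-diazo-2-oxopropyl)phosphonate, K2CO3, MeOH) turns it into the terminal alkyne F4. Branched-selective hydromethoxycarbonylation (Pd(OAc)2, 2-pyridyldiphenylphosphine, CH3SO3H, CO, MeOH) gives the 2-substituted acrylate F5; here the threitol carbon is kept as C10 and CO supplies C14. Ring-closing metathesis of F5 with the second-generation Hoveyda–Grubbs catalyst RuCl2(H2IMes)(=CH-C6H4-2-O-i-Pr) (toluene, 80 °C, 1 mM) joins C1 and C10 with loss of ethene and gives 19.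

Second: step 18, the choice between the two secondary hydroxyls of diol 23. If the 8-hydroxyl is the faster one, the order of the two acylations is turned round, setting out from 23 and coming back at 25. Diol 23 is mono-acylated with methacrylic anhydride (1.1 equiv, pyridine, −20 °C) to the 8-methacrylate 9-alcohol F6, and acetylation of F6 (Ac2O, DMAP, CH2Cl2) gives 25. Either sense of selectivity therefore leads to 25.

Third: step 20, the face selectivity of the epoxidation on the flexible ring. If the peracid delivers oxygen to the wrong face, the epoxide is built in two steps with the opposite facial sense, setting out from 25 and coming back at 26. NBS in THF/H2O at 0 °C adds Br+ to the open face of C4=C5 and water to the tertiary C4 from the other side, giving the bromohydrin F7. K2CO3 in acetone then closes the ring by backside displacement of bromide at C5, which places the epoxide oxygen on the face the peracid does not reach and gives 26.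

**Further compounds**
F1 | step 14 | C1 vinyl lactone: (3R,4S,5R)-4-[(4S,5S)-5-(TBDPS-oxymethyl)-2,2-dimethyl-1,3-dioxolan-4-yl]-5-[(1E)-2-methylhexa-1,5-dienyl]-3-(PMB-oxymethyl)oxolan-2-one | O=C1[C@@H](COCc2ccc(OC)cc2)[C@H]([C@@H]2OC(C)(C)O[C@H]2CO[Si](c2ccccc2)(c2ccccc2)C(C)(C)C)[C@@H](/C=C(\C)CCC=C)O1
F2 | step 14 | primary alcohol: (3R,4S,5R)-4-[(4S,5S)-5-(hydroxymethyl)-2,2-dimethyl-1,3-dioxolan-4-yl]-5-[(1E)-2-methylhexa-1,5-dienyl]-3-(PMB-oxymethyl)oxolan-2-one | O=C1[C@@H](COCc2ccc(OC)cc2)[C@H]([C@@H]2OC(C)(C)O[C@H]2CO)[C@@H](/C=C(\C)CCC=C)O1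
F3 | step 14 | dioxolane aldehyde: (4R,5S)-5-[(2R,3S,4R)-2-[(1E)-2-methylhexa-1,5-dienyl]-4-(PMB-oxymethyl)-5-oxooxolan-3-yl]-2,2-dimethyl-1,3-dioxolane-4-carbaldehyde | O=C1[C@@H](COCc2ccc(OC)cc2)[C@H]([C@@H]2OC(C)(C)O[C@H]2C=O)[C@@H](/C=C(\C)CCC=C)O1
F4 | step 14 | terminal alkyne: (3R,4S,5R)-4-[(4S,5S)-5-ethynyl-2,2-dimethyl-1,3-dioxolan-4-yl]-5-[(1E)-2-methylhexa-1,5-dienyl]-3-(PMB-oxymethyl)oxolan-2-one | O=C1[C@@H](COCc2ccc(OC)cc2)[C@H]([C@@H]2OC(C)(C)O[C@H]2C#C)[C@@H](/C=C(\C)CCC=C)O1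
F5 | step 14 | 2-substituted acrylate: methyl 2-[(4S,5S)-5-[(2R,3S,4R)-2-[(1E)-2-methylhexa-1,5-dienyl]-4-(PMB-oxymethyl)-5-oxooxolan-3-yl]-2,2-dimethyl-1,3-dioxolan-4-yl]prop-2-enoate | O=C1[C@@H](COCc2ccc(OC)cc2)[C@H]([C@@H]2OC(C)(C)O[C@H]2C(=C)C(=O)OC)[C@@H](/C=C(\C)CCC=C)O1
F6 | step 18 | 8-methacrylate 9-alcohol: methyl (1(10)E,4E,6R,7S,8S,9S)-9-hydroxy-8-(methacryloyloxy)germacra-1(10),4,11(13)-trien-12,6-olid-14-oate | C=C(C)C(=O)O[C@H]1[C@H]2C(=C)C(=O)O[C@@H]2/C=C(\C)CC/C=C(/C(=O)OC)[C@@H]1O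
F7 | step 20 | bromohydrin: methyl (1(10)E,4R,5S,6S,7R,8S,9S)-9-acetoxy-5-bromo-4-hydroxy-8-(methacryloyloxy)germacra-1(10),11(13)-dien-12,6-olid-14-oate | C=C(C)C(=O)O[C@H]1[C@H]2C(=C)C(=O)O[C@@H]2[C@H](Br)[C@@](O)(C)CC/C=C(/C(=O)OC)[C@@H]1OC(C)=O
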